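**Retrosynthetic overview**
- Ester C–O bond: target ⇒ linoleic acid + 4-[(1S,2R)-3,3-dimethyl-2-(3-oxobutyl)cyclobutyl]pent-4-en-1-ol.
- Side chains: 3-oxobutyl ⇒ vinyl (cross-metathesis with methyl vinyl ketone, then 1,4-reduction); 3-hydroxypropyl ⇒ isopropenyl methyl (allylic lithiation, ethylene oxide).
- The only ring ⇒ open-chain allylic alcohol by C2–C10 closure: the prenyl alkene attacks an electrophilic allyl carbon (4-exo) and the tertiary cation loses a methyl proton, as in the humulyl → caryophyllenyl step of caryophyllene synthase, here made enantioselective by an iridium catalyst.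
- C1–C11 bond ⇒ prenyl chloride (allylic electrophile) + isobutyraldehyde enolate, the counterpart of the 1,11-closure; vinyl Grignard addition then installs the allyl electrophile.
- Ring order: one ring only, closed in step 3; both stereocenters are set in that step.

Assumption: the (S)-ligand is taken to give the (2R,3S) product; if the sense of induction is the opposite, the (R)-ligand is used and nothing else changes. Atom labels C1–C15 in the explanations follow farnesane numbering (ring = C1, C2, C10, C11).

Step 1
Reactants: 1 isobutyraldehyde (2-methylpropanal); 2 prenyl chloride (1-chloro-3-methylbut-2-ene)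
Product: 3 2,2,5-trimethylhex-4-enal
Conditions: 50% aq. NaOH, Bu4NBr (5 mol%), toluene, 70 °C
Reagents that add atoms: none
Why: Phase-transfer enolate C-alkylation (SN2 at the primary allylic carbon); isobutyraldehyde has a single α-hydrogen, so only monoalkylation to the quaternary carbon can occur, and the bond made (C11 to C1) is the one formed first in the biosynthesis; no stereocenter.

Step 2
Reactants: 3 2,2,5-trimethylhex-4-enal; 4 vinylmagnesium bromide
Product: 5 rac-4,4,7-trimethylocta-1,6-dien-3-ol
Conditions: THF, 0 °C; then aq. NH4Cl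
Reagents that add atoms: none
Why: Grignard 1,2-addition to a non-enolizable α-quaternary aldehyde; the carbinol center is deliberately racemic because it is erased on ionization in step 3.

Step 3
Reactants: 5 rac-4,4,7-trimethylocta-1,6-dien-3-ol
Product: 7 (2R,3S)-2-ethenyl-1,1-dimethyl-3-(prop-1-en-2-yl)cyclobutane, via cyclobutylcarbinyl cation 6 (not isolated)
Conditions: [Ir(cod)Cl]2 (4 mol%), (S)-BINOL-derived phosphoramidite–olefin ligand (N-5H-dibenzo[b,f]azepinyl, 16 mol%), Zn(OTf)2 (20 mol%), ClCH2CH2Cl, 25–50 °C
Reagents that add atoms: none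
Why: Proposed new method: the iridium/phosphoramidite–olefin catalyst, with Zn(OTf)2 assisting loss of hydroxide, ionizes racemic 5 to a trivalent-iridium η3-allyl; its substituted terminus (C10) is attacked anti to the metal by the tethered prenyl alkene in a 4-exo mode (gem-dimethyl assistance; the syn-allyl geometry blocks the 6-endo alternative, which would need a trans-cyclohexene), giving tertiary cation 6, which loses a proton from either of its two equivalent methyl groups to give the isopropenyl group, the same alkene-onto-C10 closure and C15 deprotonation as in caryophyllene synthase; the ligand sets C10 as R by enantioconvergent face selection and C2 follows as S because the cationic 2-propyl unit and the vinyl group take the trans arrangement on the forming ring; closest known reaction types: iridium-catalysed enantioselective allyl–alkene coupling and polyene cyclization of racemic branched allylic alcohols, and allyl cation/alkene [2+2] cyclobutane formation.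

Step 4
Reactants: 7 (2R,3S)-2-ethenyl-1,1-dimethyl-3-(prop-1-en-2-yl)cyclobutane; 8 ethylene oxide (oxirane)
Product: 10 4-[(1S,2R)-2-ethenyl-3,3-dimethylcyclobutyl]pent-4-en-1-ol, via allyllithium 9 (not isolated)
Conditions: n-BuLi, TMEDA, hexane, 25 °C; then ethylene oxide, THF, −78 to 0 °C; then H2O
Reagents that add atoms: none
Why: Kinetic allylic lithiation by n-BuLi·TMEDA removes a primary hydrogen of the isopropenyl methyl group (as with limonene) rather than the tertiary ring hydrogens, and the 2-substituted allyllithium has two equivalent CH2 termini, so epoxide ring-opening gives one constitution; no stereocenter is touched.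

Step 5
Reactants: 10 4-[(1S,2R)-2-ethenyl-3,3-dimethylcyclobutyl]pent-4-en-1-ol; 11 methyl vinyl ketone (but-3-en-2-one, 3 equiv)
Product: 12 4-[(1S,2R)-3,3-dimethyl-2-[(1E)-3-oxobut-1-en-1-yl]cyclobutyl]pent-4-en-1-ol
Conditions: second-generation Grubbs catalyst (H2IMes)(PCy3)Cl2Ru=CHPh (5 mol%), CH2Cl2, 40 °C
Reagents that add atoms: none
Why: Olefin cross-metathesis: the monosubstituted vinyl group couples with the enone partner to the E-enone with loss of ethylene, while the hindered 1,1-disubstituted methylene group and the free alcohol stay out; neutral conditions leave the γ-stereocenter (C10) unchanged.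

Step 6
Reactants: 12 4-[(1S,2R)-3,3-dimethyl-2-[(1E)-3-oxobut-1-en-1-yl]cyclobutyl]pent-4-en-1-ol
Product: 13 4-[(1S,2R)-3,3-dimethyl-2-(3-oxobutyl)cyclobutyl]pent-4-en-1-ol
Conditions: [(Ph3P)CuH]6 (0.35 equiv), H2O (5 equiv), toluene/THF, 23 °C
Reagents that add atoms: none
Why: Copper hydride conjugate (1,4-) reduction: hydride adds only at the enone β-carbon and water protonates the copper enolate; the isolated alkenes, the ketone and the alcohol are inert and no stereocenter is formed.

Step 7
Reactants: 13 4-[(1S,2R)-3,3-dimethyl-2-(3-oxobutyl)cyclobutyl]pent-4-en-1-ol; 14 linoleic acid ((9Z,12Z)-octadeca-9,12-dienoic acid)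
Product: 15 4-[(1S,2R)-3,3-dimethyl-2-(3-oxobutyl)cyclobutyl]pent-4-en-1-yl (9Z,12Z)-octadeca-9,12-dienoate (IN0146)
Conditions: DCC, DMAP (10 mol%), CH2Cl2, 0 to 23 °C, argon
Reagents that add atoms: none
Why: Steglich esterification of the primary alcohol; neutral room-temperature acylation under argon keeps the skipped Z,Z-diene intact and does not affect the ketone, the methylene group or the stereocenters.

**Compound list**
1 | isobutyraldehyde (2-methylpropanal) | CC(C)C=O | starting material
2 | prenyl chloride (1-chloro-3-methylbut-2-ene) | CC(C)=CCCl | starting material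
3 | 2,2,5-trimethylhex-4-enal | CC(C)=CCC(C)(C)C=O | intermediate
4 | vinylmagnesium bromide | C=C[Mg]Br | starting material
5 | rac-4,4,7-trimethylocta-1,6-dien-3-ol | C=CC(O)C(C)(C)CC=C(C)C | intermediate
6 | 2-(trans-2-ethenyl-3,3-dimethylcyclobutyl)propan-2-yl cation (ring configuration as in 7) | C[C+](C)[C@H]1CC(C)(C)[C@@H]1C=C | intermediate
7 | (2R,3S)-2-ethenyl-1,1-dimethyl-3-(prop-1-en-2-yl)cyclobutane (trans) | C=C(C)[C@H]1CC(C)(C)[C@@H]1C=C | intermediate
8 | ethylene oxide (oxirane) | C1CO1 | starting material
9 | {2-[(1S,2R)-2-ethenyl-3,3-dimethylcyclobutyl]prop-2-en-1-yl}lithium | [Li]CC(=C)[C@H]1CC(C)(C)[C@@H]1C=C | intermediate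
10 | 4-[(1S,2R)-2-ethenyl-3,3-dimethylcyclobutyl]pent-4-en-1-ol | C=C(CCCO)[C@H]1CC(C)(C)[C@@H]1C=C | intermediate
11 | methyl vinyl ketone (but-3-en-2-one) | CC(=O)C=C | starting material
12 | 4-[(1S,2R)-3,3-dimethyl-2-[(1E)-3-oxobut-1-en-1-yl]cyclobutyl]pent-4-en-1-ol | C=C(CCCO)[C@H]1CC(C)(C)[C@@H]1/C=C/C(C)=O | intermediate
13 | 4-[(1S,2R)-3,3-dimethyl-2-(3-oxobutyl)cyclobutyl]pent-4-en-1-ol | C=C(CCCO)[C@H]1CC(C)(C)[C@@H]1CCC(C)=O | intermediate
14 | linoleic acid ((9Z,12Z)-octadeca-9,12-dienoic acid) | CCCCC/C=C\C/C=C\CCCCCCCC(=O)O | starting material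
15 | 4-[(1S,2R)-3,3-dimethyl-2-(3-oxobutyl)cyclobutyl]pent-4-en-1-yl (9Z,12Z)-octadeca-9,12-dienoate (IN0146) | C=C(CCCOC(=O)CCCCCCC/C=C\C/C=C\CCCCC)[C@H]1CC(C)(C)[C@@H]1CCC(C)=O | target

**Step count and risks**
Total steps: 7. Longest linear sequence: 7 (from 1 and 2 to 15).

Most likely to fail, first: step 3. The 4-exo attack of an unactivated alkene on the iridium allyl next to a quaternary carbon may be too slow. Cation 6 may also ring-expand to cyclopentyl products, lose the ring proton to give the isopropylidene isomer, or be hydrated. The fallback sets out from 5 and comes back at 7, replacing the proton-loss terminator by a silicon terminator. Deprotonation of 5 with n-BuLi and then n-BuLi/KOt-Bu (THF/hexane, −78 to −40 °C) gives the lithium alkoxide/allylpotassium dianion of 5 F1, metalated at a prenyl methyl group. Me3SiCl (2.2 equiv) gives trimethyl{[4,4,7-trimethyl-8-(trimethylsilyl)octa-1,6-dien-3-yl]oxy}silane F2, and K2CO3 in MeOH removes the O-silyl group to give 4,4,7-trimethyl-8-(trimethylsilyl)octa-1,6-dien-3-ol F3. The same iridium/ligand/Zn(OTf)2 system then closes the ring as an intramolecular allyl–allylsilane coupling (Hosomi–Sakurai-type SE2′ closure). The allylsilane is several orders of magnitude more nucleophilic than the prenyl alkene, and the β-silyl cation can only collapse to the exocyclic methylene, which gives 7.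

Second: step 4. Lithiation may be incomplete or unselective, and the hydrocarbon 7 is volatile. The fallback sets out from 7 and comes back at 10, replacing C–H lithiation by electrophilic allylic functionalization. Ene-type chlorination of the isopropenyl group (Ca(OCl)2, solid CO2, CH2Cl2/H2O, 0 °C; the monosubstituted vinyl group is much less reactive) gives (2R,3S)-3-(3-chloroprop-1-en-2-yl)-2-ethenyl-1,1-dimethylcyclobutane F4. Magnesium insertion (Mg turnings, THF, slow addition, 0 °C) gives {2-[(1S,2R)-2-ethenyl-3,3-dimethylcyclobutyl]prop-2-en-1-yl}magnesium chloride F5, which opens ethylene oxide 8 and gives 10 after aqueous work-up.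

Third: step 5. The vinyl group sits on a tertiary carbon next to a quaternary one and may be sluggish in metathesis, and ruthenium hydrides could isomerize the methylene group. The fallback sets out from 10 and comes back at 13, bypassing 12 and step 6, with hydrometalation/acylation in place of metathesis/reduction. Silylation (t-BuMe2SiCl, imidazole, CH2Cl2) gives tert-butyl({4-[(1S,2R)-2-ethenyl-3,3-dimethylcyclobutyl]pent-4-en-1-yl}oxy)dimethylsilane F6. Hydrozirconation with Cp2Zr(H)Cl (1.1 equiv, CH2Cl2, 23 °C), selective for the monosubstituted alkene, gives chlorobis(cyclopentadienyl)(2-{(1R,2S)-2-[5-(tert-butyldimethylsilyloxy)pent-1-en-2-yl]-4,4-dimethylcyclobutyl}ethyl)zirconium F7. CuBr·SMe2-catalysed acylation with acetyl chloride gives tert-butyl({4-[(1S,2R)-3,3-dimethyl-2-(3-oxobutyl)cyclobutyl]pent-4-en-1-yl}oxy)dimethylsilane F8, and Bu4NF in THF gives 13.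

**Further compounds**
F1 | step 3 | lithium alkoxide/allylpotassium dianion of 5 | [Li]OC(C=C)C(C)(C)CC=C(C)C[K]
F2 | step 3 | trimethyl{[4,4,7-trimethyl-8-(trimethylsilyl)octa-1,6-dien-3-yl]oxy}silane | C=CC(O[Si](C)(C)C)C(C)(C)CC=C(C)C[Si](C)(C)C
F3 | step 3 | 4,4,7-trimethyl-8-(trimethylsilyl)octa-1,6-dien-3-ol | C=CC(O)C(C)(C)CC=C(C)C[Si](C)(C)C
F4 | step 4 | (2R,3S)-3-(3-chloroprop-1-en-2-yl)-2-ethenyl-1,1-dimethylcyclobutane | ClCC(=C)[C@H]1CC(C)(C)[C@@H]1C=C
F5 | step 4 | {2-[(1S,2R)-2-ethenyl-3,3-dimethylcyclobutyl]prop-2-en-1-yl}magnesium chloride | Cl[Mg]CC(=C)[C@H]1CC(C)(C)[C@@H]1C=C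
F6 | step 5 | tert-butyl({4-[(1S,2R)-2-ethenyl-3,3-dimethylcyclobutyl]pent-4-en-1-yl}oxy)dimethylsilane | C=C(CCCO[Si](C)(C)C(C)(C)C)[C@H]1CC(C)(C)[C@@H]1C=C
F7 | step 5 | chlorobis(cyclopentadienyl)(2-{(1R,2S)-2-[5-(tert-butyldimethylsilyloxy)pent-1-en-2-yl]-4,4-dimethylcyclobutyl}ethyl)zirconium | C=C(CCCO[Si](C)(C)C(C)(C)C)[C@H]1CC(C)(C)[C@@H]1CC[Zr](Cl)(C1C=CC=C1)C1C=CC=C1
F8 | step 5 | tert-butyl({4-[(1S,2R)-3,3-dimethyl-2-(3-oxobutyl)cyclobutyl]pent-4-en-1-yl}oxy)dimethylsilane | C=C(CCCO[Si](C)(C)C(C)(C)C)[C@H]1CC(C)(C)[C@@H]1CCC(C)=O
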